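The route hinges on one disconnection in ring A: C4a, which bears the C4 carbonyl, and its neighbour C8a, which bears O1, are both made from a C4a≡C8a aryne. In one operation this aryne inserts into the carboxyl C–O bond of an (R)-β-silyloxy acid: oxygen adds to C8a, the acyl carbon moves to C4a, and the C5 acetal oxygen beside C4a steers the direction. The aryne precursor is a hexasubstituted 2-silylaryl triflate (silicon on C4a, triflate on C8a) carrying both prenyl groups, assembled by three directed metalations of a symmetric bis-carbamate that is N-silylated only once. Mitsunobu closure of ring C with inversion then sets (2S), and acid frees the two phenols.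

Key step: step 12

Remark: target atoms are numbered as in a flavanone (O1, C2, C3, C4, C4a, C5–C8, C8a; ring A is the benzo ring, ring C the pyranone) and the target SMILES is read as (2S); prenyl = 3-methylbut-2-en-1-yl, MOM = methoxymethyl, TBS = tert-butyldimethylsilyl, TMS = trimethylsilyl.

Remark: it is assumed that N-TBS carbamates, which are cleaved by aqueous acid, persist through anhydrous, acid-free handling; compounds 5 and 8 are therefore carried on crude after non-aqueous work-up.

Step 1
Reactants: 1 5-methoxyresorcinol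
Product: 2 5-methoxy-1,3-phenylene bis(N-isopropylcarbamate)
Conditions: iPrNCO (2.4 equiv), Et3N (cat.), CH2Cl2, rt
Reagents that add atoms: isopropyl isocyanate, CC(C)N=C=O
Why: Amine-catalysed addition of both equivalent phenols to the isocyanate gives aryl N-isopropylcarbamates, which are strong ortho-directing groups that can later be removed with amine base alone.

Step 2
Reactants: 2 5-methoxy-1,3-phenylene bis(N-isopropylcarbamate)
Product: 5 5-methoxy-2-(trimethylsilyl)-1,3-phenylene bis[N-(tert-butyldimethylsilyl)-N-isopropylcarbamate], via N,N′-bis(TBS) bis-carbamate 3 (not isolated), via C2 aryllithium 4 (not isolated)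
Conditions: TBSOTf (2.2 equiv), TMEDA, Et2O, 0 °C → rt; n-BuLi (3.3 equiv), TMEDA, −78 °C; TMSCl (1.5 equiv), −78 °C → rt; pentane, filtration under argon, evaporation (no aqueous work-up)
Reagents that add atoms: chlorotrimethylsilane, C[Si](C)(C)Cl; tert-butyldimethylsilyl triflate, CC(C)(C)[Si](C)(C)OS(=O)(=O)C(F)(F)F
Why: N-Silylation masks both N–H groups and directed ortho-metalation should then occur at C2, whose hydrogen is flanked by two cooperating carbamoyloxy groups whereas C4 and C6 have one carbamate beside the weaker methoxy director, so silicon is placed on the future C4a, and avoiding aqueous acid keeps the N-silyl groups in place for the next two metalations.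

Step 3
Reactants: 5 5-methoxy-2-(trimethylsilyl)-1,3-phenylene bis[N-(tert-butyldimethylsilyl)-N-isopropylcarbamate], 6 prenyl bromide
Product: 8 5-methoxy-4-prenyl-2-(trimethylsilyl)-1,3-phenylene bis[N-(tert-butyldimethylsilyl)-N-isopropylcarbamate], via C4 aryllithium 7 (not isolated)
Conditions: n-BuLi (1.2 equiv), TMEDA, Et2O, −78 °C; CuBr·SMe2 (10 mol %), 6 (1.2 equiv), −78 °C → 0 °C; pentane, filtration under argon, evaporation (no aqueous work-up)
Reagents that add atoms: none
Why: With C2 blocked and both nitrogens still silylated, directed ortho-metalation can only take place at the two equivalent positions between a carbamate and the methoxy group, and the aryllithium should undergo copper-catalysed SN2 allylation at the unhindered primary carbon of prenyl bromide to give the linear prenyl group.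

Step 4
Reactants: 8 5-methoxy-4-prenyl-2-(trimethylsilyl)-1,3-phenylene bis[N-(tert-butyldimethylsilyl)-N-isopropylcarbamate], 6 prenyl bromide
Product: 11 5-methoxy-4,6-diprenyl-2-(trimethylsilyl)-1,3-phenylene bis(N-isopropylcarbamate), via C6 aryllithium 9 (not isolated), via diprenylated N,N′-bis(TBS) bis-carbamate 10 (not isolated)
Conditions: n-BuLi (1.2 equiv), TMEDA, Et2O, −78 °C; CuBr·SMe2 (10 mol %), 6 (1.2 equiv), −78 °C → 0 °C; aq. NaHSO4 work-up
Reagents that add atoms: none
Why: The last ring hydrogen lies between the second carbamate and the methoxy group, so kinetic carbamate-directed ring lithiation at −78 °C should be preferred to deprotonation of the prenyl methylene, the same allylation completes the hexasubstituted ring, and aqueous NaHSO4 then hydrolyses both N–Si bonds to return the N–H carbamates needed for base-induced cleavage.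

Step 5
Reactants: 11 5-methoxy-4,6-diprenyl-2-(trimethylsilyl)-1,3-phenylene bis(N-isopropylcarbamate)
Product: 13 3-methoxy-5-(methoxymethoxy)-2,4-diprenyl-6-(trimethylsilyl)phenyl N-isopropylcarbamate, via mono-carbamate phenol 12 (not isolated)
Conditions: Et2NH (5 equiv), DBU (1.05 equiv), MeCN, 40 °C; evaporate; MOMCl, CH2Cl2, 0 °C
Reagents that add atoms: chloromethyl methyl ether, COCCl
Why: Base-induced E1cB cleavage of an aryl N-monoalkylcarbamate (the isocyanate being trapped by diethylamine) should stop after one of the two equivalent groups when about one equivalent of DBU is used, because the phenoxide formed makes the second aryloxide a far poorer leaving group, and O-alkylation of that phenoxide then differentiates the two oxygens without any acid that could protodesilylate C4a.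

Step 6
Reactants: 13 3-methoxy-5-(methoxymethoxy)-2,4-diprenyl-6-(trimethylsilyl)phenyl N-isopropylcarbamate
Product: 15 3-methoxy-5-(methoxymethoxy)-2,4-diprenyl-6-(trimethylsilyl)phenyl trifluoromethanesulfonate, via ortho-silyl phenol 14 (not isolated)
Conditions: Et2NH (1.2 equiv), DBU (1.5 equiv), MeCN, 40 °C; then PhNTf2 (1.5 equiv), rt
Reagents that add atoms: N-phenylbis(trifluoromethanesulfonimide), O=S(=O)(N(c1ccccc1)S(=O)(=O)C(F)(F)F)C(F)(F)F
Why: The same E1cB carbamate cleavage frees the remaining oxygen as an ortho-silyl phenoxide, which is triflated in the same flask to give the ortho-silylaryl triflate (TMS on the future C4a, triflate on C8a), a standard fluoride-triggered aryne precursor.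

Step 7
Reactants: 16 4′-hydroxyacetophenone
Product: 17 4′-(methoxymethoxy)acetophenone
Conditions: MOMCl, iPr2NEt, CH2Cl2, 0 °C → rt
Reagents that add atoms: chloromethyl methyl ether, COCCl
Why: Williamson-type O-alkylation of the phenol installs an acetal that tolerates enolate, hydride-transfer, fluoride and Mitsunobu conditions and is removed together with the ring A acetal at the end.

Step 8
Reactants: 17 4′-(methoxymethoxy)acetophenone, 18 dimethyl carbonate
Product: 19 methyl 3-[4-(methoxymethoxy)phenyl]-3-oxopropanoate
Conditions: NaH (2.2 equiv), 18 (excess), THF, reflux; then AcOH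
Reagents that add atoms: none
Why: Crossed Claisen condensation of the methyl ketone enolate with dimethyl carbonate is driven to completion by deprotonation of the β-keto ester formed.

Step 9
Reactants: 19 methyl 3-[4-(methoxymethoxy)phenyl]-3-oxopropanoate
Product: 20 methyl (3R)-3-hydroxy-3-[4-(methoxymethoxy)phenyl]propanoate
Conditions: RuCl[(R,R)-TsDPEN](p-cymene) (1 mol %), HCO2H/Et3N (5:2), 30 °C
Reagents that add atoms: none
Why: Noyori–Ikariya asymmetric transfer hydrogenation of the aryl ketone sets the only stereocentre, the (R,R)-diamine complex delivering hydride to the face that gives the (R)-benzylic alcohol, in the same sense as for simple aryl alkyl ketones.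

Step 10
Reactants: 20 methyl (3R)-3-hydroxy-3-[4-(methoxymethoxy)phenyl]propanoate
Product: 21 methyl (3R)-3-(tert-butyldimethylsilyloxy)-3-[4-(methoxymethoxy)phenyl]propanoate
Conditions: TBSCl, imidazole, DMF, rt
Reagents that add atoms: tert-butyldimethylsilyl chloride, CC(C)(C)[Si](C)(C)Cl
Why: Standard silylation of the secondary alcohol gives a silyl ether that hides the hydroxyl from the aryne and can later be removed without touching the acetals.

Step 11
Reactants: 21 methyl (3R)-3-(tert-butyldimethylsilyloxy)-3-[4-(methoxymethoxy)phenyl]propanoate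
Product: 22 (3R)-3-(tert-butyldimethylsilyloxy)-3-[4-(methoxymethoxy)phenyl]propanoic acid
Conditions: LiOH·H2O, THF/MeOH/H2O, 0 °C → rt; then 1 M HCl to pH 4, 0 °C
Reagents that add atoms: lithium hydroxide, [Li+].[OH-]
Why: Saponification of the methyl ester at low temperature followed by careful acidification should give the free acid while the silyl ether, the acetal and the stereocentre stay intact.

Step 12
Reactants: 15 3-methoxy-5-(methoxymethoxy)-2,4-diprenyl-6-(trimethylsilyl)phenyl trifluoromethanesulfonate, 22 (3R)-3-(tert-butyldimethylsilyloxy)-3-[4-(methoxymethoxy)phenyl]propanoic acid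
Product: 24 (3R)-3-(tert-butyldimethylsilyloxy)-1-[2-hydroxy-4-methoxy-6-(methoxymethoxy)-3,5-diprenylphenyl]-3-[4-(methoxymethoxy)phenyl]propan-1-one, via aryne 23 (not isolated)
Conditions: CsF (4 equiv), 15 (1.5 equiv), THF, 125 °C, sealed tube
Reagents that add atoms: none
Why: Fluoride removes the C4a silyl group and triflate leaves from C8a to give aryne 23; the caesium carboxylate of 22 adds through oxygen to C8a and the resulting C4a aryl anion attacks the new ester carbonyl through a four-membered alkoxide that opens to the ortho-acyl phenoxide, so the C8a–O and C4a–C4 bonds form in one flask. This is the known formal insertion of arynes into the C–O bond of carboxylic acids (an aryne-triggered anionic Fries-type acyl shift), applied here to a tetrasubstituted aryne. No ring of the target closes and no stereocentre is created; C2 should keep its (R) silyl ether because neither the carboxylate nor the phenoxide product is readily deprotonated next to the carbonyl. The step needs oxygen to attack C8a and not C4a, which is secured by the inductively withdrawing C5 methoxymethoxy group that polarises the aryne and stabilises the charge developing at C4a, as in 3-alkoxybenzynes. It also needs the acyl shift to outrun protonation of the aryl anion, which the aprotic medium, the sparingly soluble fluoride source and the high temperature favour.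

Step 13
Reactants: 24 (3R)-3-(tert-butyldimethylsilyloxy)-1-[2-hydroxy-4-methoxy-6-(methoxymethoxy)-3,5-diprenylphenyl]-3-[4-(methoxymethoxy)phenyl]propan-1-one
Product: 25 (3R)-3-hydroxy-1-[2-hydroxy-4-methoxy-6-(methoxymethoxy)-3,5-diprenylphenyl]-3-[4-(methoxymethoxy)phenyl]propan-1-one
Conditions: HF·pyridine, pyridine, THF, 0 °C → rt
Reagents that add atoms: none
Why: Fluoride-mediated cleavage of the secondary silyl ether with pyridine-buffered HF·pyridine is mild and non-basic, so the aryl acetals, the prenyl groups and the β-hydroxy ketone (no retro-aldol or elimination) should survive.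

Step 14
Reactants: 25 (3R)-3-hydroxy-1-[2-hydroxy-4-methoxy-6-(methoxymethoxy)-3,5-diprenylphenyl]-3-[4-(methoxymethoxy)phenyl]propan-1-one
Product: 26 (2S)-7-methoxy-5-(methoxymethoxy)-2-[4-(methoxymethoxy)phenyl]-6,8-diprenylchroman-4-one
Conditions: PPh3, DIAD, THF, 0 °C
Reagents that add atoms: none
Why: Mitsunobu etherification, in which the chelated C8a phenol displaces the activated benzylic oxygen in a 6-exo-tet SN2 closure of ring C, so C2 is inverted from (R) to the required (S).

Step 15
Reactants: 26 (2S)-7-methoxy-5-(methoxymethoxy)-2-[4-(methoxymethoxy)phenyl]-6,8-diprenylchroman-4-one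
Product: 27 (2S)-5-hydroxy-2-(4-hydroxyphenyl)-7-methoxy-6,8-diprenylchroman-4-one (CNP0121058.1)
Conditions: 3 M aq. HCl, MeOH, 45 °C
Reagents that add atoms: none
Why: Acid-catalysed methanolysis of the two aryl methoxymethyl acetals frees the C5 and C4′ phenols under conditions mild enough to spare the prenyl groups, and the flavanone stereocentre is configurationally stable in acid.

Compound list
1 | 5-methoxyresorcinol (5-methoxybenzene-1,3-diol) | COc1cc(O)cc(O)c1 | starting material
2 | 5-methoxy-1,3-phenylene bis(N-isopropylcarbamate) | COc1cc(OC(=O)NC(C)C)cc(OC(=O)NC(C)C)c1 | intermediate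
3 | 5-methoxy-1,3-phenylene bis[N-(tert-butyldimethylsilyl)-N-isopropylcarbamate] (in situ) | COc1cc(OC(=O)N(C(C)C)[Si](C)(C)C(C)(C)C)cc(OC(=O)N(C(C)C)[Si](C)(C)C(C)(C)C)c1 | intermediate
4 | 2-lithio derivative of 3 (in situ) | COc1cc(OC(=O)N(C(C)C)[Si](C)(C)C(C)(C)C)c([Li])c(OC(=O)N(C(C)C)[Si](C)(C)C(C)(C)C)c1 | intermediate
5 | 5-methoxy-2-(trimethylsilyl)-1,3-phenylene bis[N-(tert-butyldimethylsilyl)-N-isopropylcarbamate] | COc1cc(OC(=O)N(C(C)C)[Si](C)(C)C(C)(C)C)c([Si](C)(C)C)c(OC(=O)N(C(C)C)[Si](C)(C)C(C)(C)C)c1 | intermediate
6 | prenyl bromide (1-bromo-3-methylbut-2-ene) | CC(C)=CCBr | starting material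
7 | 4-lithio derivative of 5 (in situ) | COc1cc(OC(=O)N(C(C)C)[Si](C)(C)C(C)(C)C)c([Si](C)(C)C)c(OC(=O)N(C(C)C)[Si](C)(C)C(C)(C)C)c1[Li] | intermediate
8 | 5-methoxy-4-prenyl-2-(trimethylsilyl)-1,3-phenylene bis[N-(tert-butyldimethylsilyl)-N-isopropylcarbamate] | COc1cc(OC(=O)N(C(C)C)[Si](C)(C)C(C)(C)C)c([Si](C)(C)C)c(OC(=O)N(C(C)C)[Si](C)(C)C(C)(C)C)c1CC=C(C)C | intermediate
9 | 6-lithio derivative of 8 (in situ) | COc1c([Li])c(OC(=O)N(C(C)C)[Si](C)(C)C(C)(C)C)c([Si](C)(C)C)c(OC(=O)N(C(C)C)[Si](C)(C)C(C)(C)C)c1CC=C(C)C | intermediate
10 | 5-methoxy-4,6-diprenyl-2-(trimethylsilyl)-1,3-phenylene bis[N-(tert-butyldimethylsilyl)-N-isopropylcarbamate] (in situ) | COc1c(CC=C(C)C)c(OC(=O)N(C(C)C)[Si](C)(C)C(C)(C)C)c([Si](C)(C)C)c(OC(=O)N(C(C)C)[Si](C)(C)C(C)(C)C)c1CC=C(C)C | intermediate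
11 | 5-methoxy-4,6-diprenyl-2-(trimethylsilyl)-1,3-phenylene bis(N-isopropylcarbamate) | COc1c(CC=C(C)C)c(OC(=O)NC(C)C)c([Si](C)(C)C)c(OC(=O)NC(C)C)c1CC=C(C)C | intermediate
12 | 3-hydroxy-5-methoxy-4,6-diprenyl-2-(trimethylsilyl)phenyl N-isopropylcarbamate (in situ) | COc1c(CC=C(C)C)c(O)c([Si](C)(C)C)c(OC(=O)NC(C)C)c1CC=C(C)C | intermediate
13 | 3-methoxy-5-(methoxymethoxy)-2,4-diprenyl-6-(trimethylsilyl)phenyl N-isopropylcarbamate | COCOc1c(CC=C(C)C)c(OC)c(CC=C(C)C)c(OC(=O)NC(C)C)c1[Si](C)(C)C | intermediate
14 | 3-methoxy-5-(methoxymethoxy)-2,4-diprenyl-6-(trimethylsilyl)phenol (in situ) | COCOc1c(CC=C(C)C)c(OC)c(CC=C(C)C)c(O)c1[Si](C)(C)C | intermediate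
15 | 3-methoxy-5-(methoxymethoxy)-2,4-bis(3-methylbut-2-en-1-yl)-6-(trimethylsilyl)phenyl trifluoromethanesulfonate | COCOc1c(CC=C(C)C)c(OC)c(CC=C(C)C)c(OS(=O)(=O)C(F)(F)F)c1[Si](C)(C)C | intermediate
16 | 4′-hydroxyacetophenone | CC(=O)c1ccc(O)cc1 | starting material
17 | 4′-(methoxymethoxy)acetophenone | CC(=O)c1ccc(OCOC)cc1 | intermediate
18 | dimethyl carbonate | COC(=O)OC | starting material
19 | methyl 3-[4-(methoxymethoxy)phenyl]-3-oxopropanoate | COC(=O)CC(=O)c1ccc(OCOC)cc1 | intermediate
20 | methyl (3R)-3-hydroxy-3-[4-(methoxymethoxy)phenyl]propanoate | COC(=O)C[C@@H](O)c1ccc(OCOC)cc1 | intermediate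
21 | methyl (3R)-3-(tert-butyldimethylsilyloxy)-3-[4-(methoxymethoxy)phenyl]propanoate | COC(=O)C[C@@H](O[Si](C)(C)C(C)(C)C)c1ccc(OCOC)cc1 | intermediate
22 | (3R)-3-(tert-butyldimethylsilyloxy)-3-[4-(methoxymethoxy)phenyl]propanoic acid | OC(=O)C[C@@H](O[Si](C)(C)C(C)(C)C)c1ccc(OCOC)cc1 | intermediate
23 | 4-methoxy-6-(methoxymethoxy)-3,5-diprenylbenzyne, the C4a≡C8a aryne (in situ) | COCOC1=C(CC=C(C)C)C(OC)=C(CC=C(C)C)C#C1 | intermediate
24 | (3R)-3-(tert-butyldimethylsilyloxy)-1-[2-hydroxy-4-methoxy-6-(methoxymethoxy)-3,5-diprenylphenyl]-3-[4-(methoxymethoxy)phenyl]propan-1-one | COCOc1c(CC=C(C)C)c(OC)c(CC=C(C)C)c(O)c1C(=O)C[C@@H](O[Si](C)(C)C(C)(C)C)c1ccc(OCOC)cc1 | intermediate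
25 | (3R)-3-hydroxy-1-[2-hydroxy-4-methoxy-6-(methoxymethoxy)-3,5-diprenylphenyl]-3-[4-(methoxymethoxy)phenyl]propan-1-one | COCOc1c(CC=C(C)C)c(OC)c(CC=C(C)C)c(O)c1C(=O)C[C@@H](O)c1ccc(OCOC)cc1 | intermediate
26 | (2S)-7-methoxy-5-(methoxymethoxy)-2-[4-(methoxymethoxy)phenyl]-6,8-diprenylchroman-4-one | COc1c(CC=C(C)C)c(OCOC)c2c(c1CC=C(C)C)O[C@H](c1ccc(OCOC)cc1)CC2=O | intermediate
27 | (2S)-5-hydroxy-2-(4-hydroxyphenyl)-7-methoxy-6,8-diprenylchroman-4-one | COc1c(CC=C(C)C)c(O)c2c(c1CC=C(C)C)O[C@H](c1ccc(O)cc1)CC2=O | target

Total step count: 15. Longest linear sequence: 10 steps (steps 1–6, then 12–15); the acid branch (steps 7–11) has 5 steps and joins at step 12.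

Steps most likely to fail

Step 12. The C4a aryl anion may be protonated before it reaches the acyl carbon, so that only O-arylation occurs. The crowded aryne may also be diverted by ene-type reactions with prenyl groups, and fluoride at 125 °C may attack the secondary silyl ether. The fallback forms the two bonds in separate operations and sets out from 15 and 22. The aryne is generated under the mild conditions known to give aryl esters from carboxylic acids (CsF, MeCN, rt), which should give 3-methoxy-5-(methoxymethoxy)-2,4-diprenylphenyl (3R)-3-(tert-butyldimethylsilyloxy)-3-[4-(methoxymethoxy)phenyl]propanoate F1, with oxygen on C8a and hydrogen on C4a. Irradiation of F1 (254 nm, degassed MeCN) should then move the acyl group to C4a, the only free ortho position, by photo-Fries rearrangement. The ortho-hydroxyaryl ketone formed is protected from further photochemistry by its internal hydrogen bond. The fallback comes back to the route at 24.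

Step 4. Hydrolytic loss of N–Si bonds during the two non-aqueous carry-overs would expose N–H groups, so that n-BuLi triggers isocyanate elimination from the carbamate instead of ring metalation; deprotonation of the prenyl methylene may add to the loss. The fallback sets out from crude 8 and gives up the carry-over of silylated material in favour of a purified N–H intermediate. Aqueous NaHSO4 work-up of 8 should give 5-methoxy-4-prenyl-2-(trimethylsilyl)-1,3-phenylene bis(N-isopropylcarbamate) F2, which is stable to air and is purified by chromatography. Fresh N-silylation of F2 (TBSOTf (2.2 equiv), TMEDA, Et2O, 0 °C → rt) regenerates 8 in the flask immediately before metalation, which is then run with n-BuLi (3.3 equiv) as in step 2. The fallback comes back to the route at 8.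

Step 14. Elimination of the activated β-hydroxy ketone to the 2′-hydroxychalcone, which recloses without facial control, or ionisation at the 4-alkoxybenzylic carbon would erode the enantiomeric purity at C2. The fallback sets out from 26 of insufficient purity and upgrades it by kinetic resolution through asymmetric transfer hydrogenation (Cp*RhCl[(R,R)-TsDPEN] (1 mol %), HCO2H/Et3N, EtOAc, rt). The (2R)-ketone should be reduced faster, to (2R,4R)-7-methoxy-5-(methoxymethoxy)-2-[4-(methoxymethoxy)phenyl]-6,8-diprenylchroman-4-ol F3, which is separated by chromatography from unreacted (2S)-ketone. The fallback comes back to the route at 26.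

Further compounds
F1 | step 12 | 3-methoxy-5-(methoxymethoxy)-2,4-diprenylphenyl (3R)-3-(tert-butyldimethylsilyloxy)-3-[4-(methoxymethoxy)phenyl]propanoate | COCOc1cc(OC(=O)C[C@@H](O[Si](C)(C)C(C)(C)C)c2ccc(OCOC)cc2)c(CC=C(C)C)c(OC)c1CC=C(C)C
F2 | step 4 | 5-methoxy-4-prenyl-2-(trimethylsilyl)-1,3-phenylene bis(N-isopropylcarbamate) | COc1cc(OC(=O)NC(C)C)c([Si](C)(C)C)c(OC(=O)NC(C)C)c1CC=C(C)C
F3 | step 14 | (2R,4R)-7-methoxy-5-(methoxymethoxy)-2-[4-(methoxymethoxy)phenyl]-6,8-diprenylchroman-4-ol | COc1c(CC=C(C)C)c(OCOC)c2c(c1CC=C(C)C)O[C@@H](c1ccc(OCOC)cc1)C[C@H]2O
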